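**Plan**
Locants: lactone O1, C2 (C=O), C3, C4 (its CH2OH carbon is C4'), C5; side chain C6–C20 (hydroxymethyl on C8 is C8').
1. Retrosynthesis: cut O1–C5 and C2–C3 of the butenolide (CO2 plus a C3–C4–C5 unit), then the C7=C8 alkene (Wittig), then C9–C10 (acetoacetate alkylation of farnesyl bromide).
2. Enabling feature: the two oxygens on C4' and C5 flank C4 in a 1,3-relationship, so they can be tied as an oxetane ring (O, C5, C4, C4') carrying an exocyclic C3=C4 alkene with iodine on C3 cis to C5.
3. Forward: ynone → (S)-propargylic alcohol → anti-carbomagnesiation/iodination/oxidation → alkylidene oxetane → phosphonium salt; separately farnesyl bromide → α-silyloxy ketone; Z-selective Wittig joins them.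
4. Key event: iodine–lithium exchange, capture of CO2 at C3, then strain-release opening of the oxetane at C5 by the new carboxyl group closes the lactone and frees the C4' hydroxymethyl group in one operation; desilylation ends the route.
5. Stereochemistry: C5 from asymmetric transfer hydrogenation (S), kept through oxetane formation, inverted to (R) by SN2 in the key step; alkene geometries from anti-carbomagnesiation (C3=C4), the Wittig reaction (C7=C8), SeO2 oxidation (C19=C20) and farnesyl bromide.

Key step: step 12

Remark: the (S,S)-catalyst of step 2 is assumed to give the (S)-carbinol, as it does for simple alkynyl ketones; if the sense proved opposite, the enantiomeric catalyst would be used.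

**Step 1**
Reactants: 1 3-chloropropanoyl chloride; 2 bis(trimethylsilyl)acetylene
Product: 3 5-chloro-1-(trimethylsilyl)pent-1-yn-3-one
Conditions: AlCl3 (1.1 equiv), CH2Cl2, 0 °C
Reagents that add atoms: none
Why: Friedel–Crafts-type ipso-acylation of an alkynylsilane (acylium attack at the silicon-bearing carbon, loss of Me3SiCl) should stop at mono-acylation because the ynone is deactivated.

**Step 2**
Reactants: 3 5-chloro-1-(trimethylsilyl)pent-1-yn-3-one
Product: 4 (S)-5-chloro-1-(trimethylsilyl)pent-1-yn-3-ol
Conditions: RuCl[(S,S)-TsDPEN](p-cymene) (1 mol %), i-PrOH, 25 °C, no added base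
Reagents that add atoms: none
Why: Noyori asymmetric transfer hydrogenation of alkynyl ketones is highly enantioselective and sets C5 as (S) by catalyst control, and the base-free conditions should spare the β-chloro ketone from elimination.

**Step 3**
Reactants: 4 (S)-5-chloro-1-(trimethylsilyl)pent-1-yn-3-ol
Product: 5 (S)-5-chloropent-1-yn-3-ol
Conditions: K2CO3 (0.2 equiv), MeOH, 0 °C
Reagents that add atoms: none
Why: Mild methanolysis of the C(sp)–Si bond (protodesilylation) frees the terminal alkyne without touching C5 or the primary chloride.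

**Step 4**
Reactants: 5 (S)-5-chloropent-1-yn-3-ol
Product: 8 (S,Z)-5-chloro-2-(iodomethylene)pentane-1,3-diol, via cyclic vinylmagnesium alkoxide 6 (not isolated), via iodo allylsilane 7 (not isolated)
Conditions: i-PrOMe2SiCH2MgCl (3 equiv), CuI (10 mol %), Et2O–THF, 0 °C → reflux; I2, −40 → 0 °C; crude silane: KF, KHCO3, 30% H2O2, THF–MeOH, rt
Reagents that add atoms: (isopropoxydimethylsilyl)methylmagnesium chloride CC(C)O[Si](C)(C)C[Mg]Cl; iodine II; hydrogen peroxide OO
Why: Copper-catalysed anti-carbomagnesiation of the propargylic alkoxide puts the CH2Si group on C4 and magnesium on C3 inside a five-membered chelate, so iodine enters cis to C5, and Tamao–Fleming oxidation then turns C4'–Si into C4'–OH with C5 untouched.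

**Step 5**
Reactants: 8 (S,Z)-5-chloro-2-(iodomethylene)pentane-1,3-diol
Product: 10 (S,Z)-2-(2-chloroethyl)-3-(iodomethylene)oxetane, via primary trisylate 9 (not isolated)
Conditions: NaH (2.5 equiv), THF, 0 °C; N-(2,4,6-triisopropylbenzenesulfonyl)imidazole (1.05 equiv), 0 → 40 °C, high dilution
Reagents that add atoms: none
Why: The bulky sulfonyl imidazole should sulfonylate only the primary allylic alkoxide, and 4-exo-tet Williamson closure by the C5 alkoxide (C5–O bond intact, so retention at C5) should give the alkylidene oxetane, by analogy with methylenecyclobutane formation from 2-methylene-1,3-dielectrophiles.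

**Step 6**
Reactants: 10 (S,Z)-2-(2-chloroethyl)-3-(iodomethylene)oxetane
Product: 11 {2-[(2S,3Z)-3-(iodomethylene)oxetan-2-yl]ethyl}triphenylphosphonium iodide
Conditions: PPh3 (1.5 equiv), NaI (2 equiv), MeCN, 80 °C
Reagents that add atoms: triphenylphosphine c1ccc(cc1)P(c1ccccc1)c1ccccc1; sodium iodide [Na+].[I-]
Why: In situ Finkelstein exchange and SN2 quaternisation of the phosphine at the primary carbon should proceed under neutral conditions that leave the oxetane and the alkenyl iodide alone.

**Step 7**
Reactants: 12 (2E,6E)-farnesyl bromide; 13 ethyl acetoacetate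
Product: 15 (5E,9E)-6,10,14-trimethylpentadeca-5,9,13-trien-2-one (farnesylacetone), via keto ester 14 (not isolated)
Conditions: NaOEt (1.0 equiv), 13 (1.5 equiv), EtOH, 0 °C → rt; 2 M NaOH, 60 °C; HCl to pH 3, 60 °C
Reagents that add atoms: none
Why: Acetoacetic ester synthesis: SN2 alkylation at the primary allylic bromide keeps both alkene geometries, and saponification with decarboxylation gives the methyl ketone (C8–C10 in place).

**Step 8**
Reactants: 15 (5E,9E)-farnesylacetone
Product: 16 (5E,9E,13E)-15-hydroxy-6,10,14-trimethylpentadeca-5,9,13-trien-2-one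
Conditions: SeO2 (0.1 equiv), t-BuOOH (3 equiv), salicylic acid (0.1 equiv), CH2Cl2, 0 °C → rt
Reagents that add atoms: tert-butyl hydroperoxide CC(C)(C)OO
Why: SeO2 allylic oxidation (ene reaction, then [2,3] shift) is selective for the E-methyl group of the terminal, most electron-rich trisubstituted alkene, as with farnesyl and geranylacetone derivatives, and so sets the 13E allylic alcohol.

**Step 9**
Reactants: 16 (5E,9E,13E)-15-hydroxy-6,10,14-trimethylpentadeca-5,9,13-trien-2-one
Product: 18 (5E,9E,13E)-1,15-dihydroxy-6,10,14-trimethylpentadeca-5,9,13-trien-2-one, via sodium enolate 17 (not isolated)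
Conditions: NaN(SiMe3)2 (2.2 equiv), THF, −78 °C; 2-(phenylsulfonyl)-3-phenyloxaziridine (1.3 equiv), −78 °C; AcOH
Reagents that add atoms: 2-(phenylsulfonyl)-3-phenyloxaziridine O=S(=O)(N1OC1c1ccccc1)c1ccccc1
Why: Kinetic deprotonation of the methyl ketone at the methyl group and Davis oxidation of the enolate should install the C8' oxygen; no stereocentre is formed.

**Step 10**
Reactants: 18 (5E,9E,13E)-1,15-dihydroxy-6,10,14-trimethylpentadeca-5,9,13-trien-2-one
Product: 19 (5E,9E,13E)-1,15-bis(tert-butyldimethylsilyloxy)-6,10,14-trimethylpentadeca-5,9,13-trien-2-one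
Conditions: TBSCl (2.5 equiv), imidazole (5 equiv), DMF, 0 °C → rt
Reagents that add atoms: tert-butyldimethylsilyl chloride CC(C)(C)[Si](C)(C)Cl
Why: Standard silylation of two primary hydroxyl groups gives the α-silyloxy ketone needed for the Wittig step.

**Step 11**
Reactants: 11 {2-[(2S,3Z)-3-(iodomethylene)oxetan-2-yl]ethyl}triphenylphosphonium iodide; 19 bis-silyl ketone
Product: 21 (2S,3Z)-3-(iodomethylene)-2-[(2Z,6E,10E,14E)-16-(tert-butyldimethylsilyloxy)-3-(tert-butyldimethylsilyloxymethyl)-7,11,15-trimethylhexadeca-2,6,10,14-tetraen-1-yl]oxetane, via ylide 20 (not isolated)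
Conditions: 11 (1.2 equiv), NaN(SiMe3)2 (1.15 equiv), THF, −78 → 0 °C; then 19, −78 °C → rt
Reagents that add atoms: none
Why: The Wittig reaction of an α-oxygenated ketone with a salt-free, non-stabilised ylide is known to place the new chain cis to the CH2O group, which should set the C7=C8 alkene as Z while the oxetane, the alkenyl iodide and C5 are unaffected.

**Step 12**
Reactants: 21 alkenyl iodide oxetane
Product: 24 (R)-5-[(2Z,6E,10E,14E)-16-(tert-butyldimethylsilyloxy)-3-(tert-butyldimethylsilyloxymethyl)-7,11,15-trimethylhexadeca-2,6,10,14-tetraen-1-yl]-4-(hydroxymethyl)furan-2(5H)-one, via vinyllithium 22 (not isolated), via carboxylic acid 23 (not isolated)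
Conditions: t-BuLi (2.1 equiv), Et2O, −78 °C, 10 min; CO2 (dry gas), −78 → −20 °C; cold 0.5 M HCl to pH 4, extract; crude acid: PPTS (10 mol %), CH2Cl2, 0 °C → rt
Reagents that add atoms: carbon dioxide O=C=O
Why: Iodine–lithium exchange gives the configurationally stable alkenyllithium 22 with lithium syn to C5, and its addition to CO2 makes the C3–C2 bond; on acidification the carboxyl group of 23 attacks C5 of the activated oxetane from the side opposite the ring oxygen and makes the O1–C5 bond, releasing about 25 kcal/mol of ring strain and unmasking the C4' hydroxymethyl group. The closest known reaction types are the carboxylation of alkenyllithiums and the acid-promoted isomerisation of oxetane carboxylic acids to lactones. The lactone closes in the 5-exo-tet mode, with the breaking C5–O bond lying in the plane of the C3=C4 alkene and nearly collinear with the incoming oxygen. C5 is the only stereocentre and is inverted by this SN2 displacement, (S) in 21 to (R) in 24. The step needs regioselectivity between the oxetane carbons C5 and C4' and chemoselective metalation; the Z alkene lets the carboxyl reach C5 only, and the alkenyl iodide exchanges far faster than any other site reacts at −78 °C.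

**Step 13**
Reactants: 24 butenolide bis-silyl ether
Product: 25 Hippolide F
Conditions: HF·pyridine, pyridine, THF, 0 °C → rt
Reagents that add atoms: none
Why: Buffered fluoride desilylation of the two primary allylic silyl ethers should leave the butenolide, the alkenes and C5 intact.

**Compound list**
1 | 3-chloropropanoyl chloride | O=C(Cl)CCCl | starting material
2 | bis(trimethylsilyl)acetylene | C[Si](C)(C)C#C[Si](C)(C)C | starting material
3 | 5-chloro-1-(trimethylsilyl)pent-1-yn-3-one | C[Si](C)(C)C#CC(=O)CCCl | intermediate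
4 | (S)-5-chloro-1-(trimethylsilyl)pent-1-yn-3-ol | C[Si](C)(C)C#C[C@@H](O)CCCl | intermediate
5 | (S)-5-chloropent-1-yn-3-ol | C#C[C@@H](O)CCCl | intermediate
6 | cyclic vinylmagnesium alkoxide, (S)-5-(2-chloroethyl)-4-[(isopropoxydimethylsilyl)methyl]-2,5-dihydro-1,2-oxamagnesole | CC(C)O[Si](C)(C)CC1=C[Mg]O[C@H]1CCCl | intermediate
7 | (S,E)-1-chloro-4-(iodomethylene)-5-(isopropoxydimethylsilyl)pentan-3-ol | I/C=C(/C[Si](C)(C)OC(C)C)[C@@H](O)CCCl | intermediate
8 | (S,Z)-5-chloro-2-(iodomethylene)pentane-1,3-diol | I/C=C(/CO)[C@@H](O)CCCl | intermediate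
9 | sodium alkoxide of the primary 2,4,6-triisopropylbenzenesulfonate of 8 | I/C=C(/COS(=O)(=O)c1c(C(C)C)cc(C(C)C)cc1C(C)C)[C@@H]([O-])CCCl.[Na+] | intermediate
10 | (S,Z)-2-(2-chloroethyl)-3-(iodomethylene)oxetane | I/C=C1/CO[C@H]1CCCl | intermediate
11 | {2-[(2S,3Z)-3-(iodomethylene)oxetan-2-yl]ethyl}triphenylphosphonium iodide | I/C=C1/CO[C@H]1CC[P+](c2ccccc2)(c2ccccc2)c2ccccc2.[I-] | intermediate
12 | (2E,6E)-farnesyl bromide | CC(C)=CCC/C(C)=C/CC/C(C)=C/CBr | starting material
13 | ethyl acetoacetate | CCOC(=O)CC(C)=O | starting material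
14 | ethyl (4E,8E)-2-acetyl-5,9,13-trimethyltetradeca-4,8,12-trienoate | CCOC(=O)C(C/C=C(\C)CC/C=C(\C)CCC=C(C)C)C(C)=O | intermediate
15 | (5E,9E)-6,10,14-trimethylpentadeca-5,9,13-trien-2-one | CC(=O)CC/C=C(\C)CC/C=C(\C)CCC=C(C)C | intermediate
16 | (5E,9E,13E)-15-hydroxy-6,10,14-trimethylpentadeca-5,9,13-trien-2-one | CC(=O)CC/C=C(\C)CC/C=C(\C)CC/C=C(\C)CO | intermediate
17 | disodium enolate alkoxide of 16 | C=C([O-])CC/C=C(\C)CC/C=C(\C)CC/C=C(\C)C[O-].[Na+].[Na+] | intermediate
18 | (5E,9E,13E)-1,15-dihydroxy-6,10,14-trimethylpentadeca-5,9,13-trien-2-one | O=C(CO)CC/C=C(\C)CC/C=C(\C)CC/C=C(\C)CO | intermediate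
19 | (5E,9E,13E)-1,15-bis(tert-butyldimethylsilyloxy)-6,10,14-trimethylpentadeca-5,9,13-trien-2-one | CC(C)(C)[Si](C)(C)OCC(=O)CC/C=C(\C)CC/C=C(\C)CC/C=C(\C)CO[Si](C)(C)C(C)(C)C | intermediate
20 | {2-[(2S,3Z)-3-(iodomethylene)oxetan-2-yl]ethylidene}triphenylphosphorane | I/C=C1/CO[C@H]1CC=P(c2ccccc2)(c2ccccc2)c2ccccc2 | intermediate
21 | (2S,3Z)-3-(iodomethylene)-2-[(2Z,6E,10E,14E)-16-(tert-butyldimethylsilyloxy)-3-(tert-butyldimethylsilyloxymethyl)-7,11,15-trimethylhexadeca-2,6,10,14-tetraen-1-yl]oxetane | I/C=C1/CO[C@H]1C/C=C(\CO[Si](C)(C)C(C)(C)C)CC/C=C(\C)CC/C=C(\C)CC/C=C(\C)CO[Si](C)(C)C(C)(C)C | intermediate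
22 | alkenyllithium from 21 (lithium in place of iodine) | [Li]/C=C1/CO[C@H]1C/C=C(\CO[Si](C)(C)C(C)(C)C)CC/C=C(\C)CC/C=C(\C)CC/C=C(\C)CO[Si](C)(C)C(C)(C)C | intermediate
23 | (Z)-2-{(S)-2-[(2Z,6E,10E,14E)-16-(tert-butyldimethylsilyloxy)-3-(tert-butyldimethylsilyloxymethyl)-7,11,15-trimethylhexadeca-2,6,10,14-tetraen-1-yl]oxetan-3-ylidene}acetic acid | O=C(O)/C=C1/CO[C@H]1C/C=C(\CO[Si](C)(C)C(C)(C)C)CC/C=C(\C)CC/C=C(\C)CC/C=C(\C)CO[Si](C)(C)C(C)(C)C | intermediate
24 | (R)-5-[(2Z,6E,10E,14E)-16-(tert-butyldimethylsilyloxy)-3-(tert-butyldimethylsilyloxymethyl)-7,11,15-trimethylhexadeca-2,6,10,14-tetraen-1-yl]-4-(hydroxymethyl)furan-2(5H)-one | OCC1=CC(=O)O[C@@H]1C/C=C(\CO[Si](C)(C)C(C)(C)C)CC/C=C(\C)CC/C=C(\C)CC/C=C(\C)CO[Si](C)(C)C(C)(C)C | intermediate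
25 | Hippolide F, (R)-4-(hydroxymethyl)-5-[(2Z,6E,10E,14E)-16-hydroxy-3-(hydroxymethyl)-7,11,15-trimethylhexadeca-2,6,10,14-tetraen-1-yl]furan-2(5H)-one | C/C(=C\CC/C(C)=C/CC/C(C)=C/CC/C(=C/C[C@H]1OC(=O)C=C1CO)CO)CO | target

**Totals**
Total step count: 13.
Longest linear sequence: 9 steps (steps 1–6, then 11–13); the ketone branch is steps 7–10.

**Steps most likely to fail**

Step 12. The exchange could be spoiled by addition of tert-butyllithium to the strained exocyclic alkene or by proton transfer before CO2 is captured, and the opening could be intercepted by an external nucleophile. The fallback sets out from 21 and brings in C2 under neutral conditions from carbon monoxide: methoxycarbonylation of the alkenyl iodide (PdCl2(PPh3)2, CO, MeOH, Et3N, DMF, 50 °C) should give the methyl (Z)-oxetanylideneacetate F1, and saponification (LiOH, THF–H2O) returns to the route at acid 23, which is then opened to 24 as in step 12.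

Step 4. The silylmethyl Grignard reagent could add too slowly, the vinylmagnesium intermediate could alkylate the pendant chloride, or iodine could attack the allylsilane. The fallback sets out from 5 and uses the better-behaved vinyl Grignard reagent as a masked hydroxymethyl group: anti-carbomagnesiation with vinylmagnesium chloride followed by iodine should give (S,Z)-1-chloro-4-(iodomethylene)hex-5-en-3-ol F2. Dihydroxylation of the unhindered terminal vinyl group (OsO4 cat., N-methylmorpholine N-oxide) and cleavage with NaIO4 gives (S,E)-5-chloro-3-hydroxy-2-(iodomethylene)pentanal F3, and NaBH4/CeCl3·7H2O reduction returns to the route at 8.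

Step 5. Sulfonylation could stray to the secondary hydroxyl group, which would invert C5 on closure and erode enantiomeric purity, or intermolecular etherification could outrun the 4-exo closure. The fallback sets out from 5 and builds the oxetane before the alkene: gold-catalysed oxidative cyclisation of the propargylic alcohol ((Ph3P)AuNTf2, a pyridine N-oxide, HNTf2, 1,2-dichloroethane, rt) should give (S)-2-(2-chloroethyl)oxetan-3-one F4 with the C5–O bond untouched. Wittig iodomethylenation (Ph3P=CHI from (iodomethyl)triphenylphosphonium iodide and NaN(SiMe3)2, THF, −78 °C) returns to the route at 10 after chromatographic separation from its E isomer, for which no geometric control is expected.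

**Further compounds**
F1 | step 12 | methyl (Z)-2-{(S)-2-[(2Z,6E,10E,14E)-16-(tert-butyldimethylsilyloxy)-3-(tert-butyldimethylsilyloxymethyl)-7,11,15-trimethylhexadeca-2,6,10,14-tetraen-1-yl]oxetan-3-ylidene}acetate | COC(=O)/C=C1/CO[C@H]1C/C=C(\CO[Si](C)(C)C(C)(C)C)CC/C=C(\C)CC/C=C(\C)CC/C=C(\C)CO[Si](C)(C)C(C)(C)C
F2 | step 4 | (S,Z)-1-chloro-4-(iodomethylene)hex-5-en-3-ol | I/C=C(/C=C)[C@@H](O)CCCl
F3 | step 4 | (S,E)-5-chloro-3-hydroxy-2-(iodomethylene)pentanal | I/C=C(/C=O)[C@@H](O)CCCl
F4 | step 5 | (S)-2-(2-chloroethyl)oxetan-3-one | O=C1CO[C@H]1CCCl
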